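The route rests on the C3–C4 bond of the aminopropyl arm (spermidine numbering N1–C2–C3–C4–N5–C6–C7–C8–C9–N10). Two features are exploited. One is the 1,3-relationship of N1 and N5, a Mannich retron. The other is the hidden symmetry of the N5,N10-diacylated butane-1,4-diamine half. C4 first serves as a one-carbon clip that ties N5 and N10 into a symmetric 1,3-diacyl-1,3-diazepane ring. In the key step a silyl triflate opens this aminal to an N-acyl methyleneiminium ion. The β-carbon of an N-vinyl cinnamamide attacks it, and triethylsilane reduces the second N-acyliminium carbon in the same flask. Ring opening, desymmetrisation and fragment union thus coincide. The phenols travel as methyl ethers.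

Key step: step 4

Remark: acid chloride 2 and stabilised N-vinylformamide 6 are taken as commercial, and all cinnamoyl compounds are handled with exclusion of light because the E alkenes photoisomerise.

Step 1
Reactants: 1 butane-1,4-diamine (putrescine); 2 (E)-4-methoxycinnamoyl chloride (2 equiv)
Product: 3 N,N'-bis[(E)-4-methoxycinnamoyl]butane-1,4-diamine
Conditions: 2 M aq NaOH, CH2Cl2, 0 °C → rt
Reagents that add atoms: none
Why: Schotten–Baumann acylation, in which both primary amines outcompete hydroxide for the acid chloride and the sparingly soluble bisamide should separate from the two-phase mixture with its E alkenes untouched.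

Step 2
Reactants: 3 N,N'-bis[(E)-4-methoxycinnamoyl]butane-1,4-diamine; 4 paraformaldehyde (1.05 equiv CH2O)
Product: 5 1,3-bis[(E)-4-methoxycinnamoyl]-1,3-diazepane
Conditions: p-TsOH·H2O (10 mol %), 1,2-dichloroethane (about 5 mM), reflux, 4 Å MS in a Soxhlet thimble
Reagents that add atoms: none
Why: Acid-catalysed N-amidomethylation (Tscherniac–Einhorn-type condensation at nitrogen, the reaction that turns lactams and formaldehyde into N,N'-methylenebis-lactams): one amide is hydroxymethylated, water is lost to give an N-acyliminium ion, the second amide N–H closes the ring 7-endo-trig, and reversibility at high dilution with removal of water should drain oligomers into the monomeric aminal.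

Step 3
Reactants: 6 N-vinylformamide; 2 (E)-4-methoxycinnamoyl chloride
Product: 8 (E)-3-(4-methoxyphenyl)-N-vinylacrylamide, via N-formyl imide 7 (not isolated)
Conditions: Et3N, DMAP (10 mol %), THF, 0 °C → rt; then 2 M aq NaOH, 0 °C
Reagents that add atoms: none
Why: DMAP-catalysed N-acylation of the secondary formamide gives the mixed imide 7, whose unhindered, non-conjugated formyl carbonyl is attacked by hydroxide far faster than the cinnamoyl carbonyl, so chemoselective deformylation (imide hydrolysis) should release the secondary enamide with the vinyl group and the E alkene intact.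

Step 4
Reactants: 5 1,3-bis[(E)-4-methoxycinnamoyl]-1,3-diazepane (1.2 equiv); 8 (E)-3-(4-methoxyphenyl)-N-vinylacrylamide
Product: 12 N1,N5,N10-tris[(E)-4-methoxycinnamoyl]spermidine, via methyleneiminium triflate 9 (not isolated), via oxazinium triflate 10 (not isolated), via silyl imidate 11 (not isolated)
Conditions: 5, TMSOTf (1.3 equiv), 4 Å MS, CH2Cl2, −40 °C; slow addition of 8, → 0 °C; then Et3SiH (3 equiv), 0 °C → rt; aq NaHCO3
Reagents that add atoms: none
Why: TMSOTf silylates one of the two equivalent amide oxygens of 5, the aminal C–N bond ionises and the seven-membered ring opens to the N-acyl-N-alkyl methyleneiminium ion 9, in which the departing amide (the later N10 amide) waits as its O-silyl imidate. The nucleophilic terminal CH2 of the secondary enamide 8 attacks the CH2=N+ carbon and forms the C3–C4 bond; the closest known reaction types are α-amidoalkylation with N,N'-methylenebis(amides or carbamates) as Lewis-acid-triggered N-acyliminium precursors and the aza-ene/Mannich addition of enamides and enecarbamates to N-acyliminium ions, which gives 1,3-diamine derivatives after reduction. The only ring closed is transient: the N5 carbonyl oxygen captures the new N-acyliminium carbon 6-exo-trig (overall a polar [4+2] of the O=C–N+=CH2 heterodiene with the enamide) to give oxazinium salt 10, which stores this second electrophile and keeps it from another molecule of 8. Et3SiH is added only after 8 is consumed, so that 9 is not reduced to an N-methyl amide; it delivers hydride to the carbon next to N1 through the ring-chain equilibrium of 10 (ionic hydrogenation), and the bicarbonate work-up hydrolyses silyl imidate 11 to 12. The N,O-acetal stereocentre of 10 forms as a racemate and is erased by the hydride, so no stereocentre needs control, and the three E alkenes meet neither light, radicals nor metal hydrides. The step needs monofunctionalisation of a symmetric bisamide and attack by the enamide carbon rather than by nitrogen, the anisyl rings or the cinnamoyl alkenes: 5 holds exactly one electrophilic carbon and both modes of ring opening give the same ion, while the enamide β-carbon is by far the best π-nucleophile present.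

Step 5
Reactants: 12 N1,N5,N10-tris[(E)-4-methoxycinnamoyl]spermidine
Product: 13 N1,N5,N10-(E)-tri-p-coumaroylspermidine
Conditions: BBr3 (10 equiv, 1 M in CH2Cl2), CH2Cl2, −78 °C → rt, dark; then ice/H2O, extraction with EtOAc
Reagents that add atoms: none
Why: Lewis-acid aryl methyl ether cleavage, in which BBr3 binds each anisyl oxygen (and, unproductively, each amide oxygen, hence the excess), bromide removes the methyl group by SN2 and hydrolysis of the aryl borates should free the three phenols while the amides and E alkenes stay inert.

Compound list
1 | butane-1,4-diamine (putrescine) | NCCCCN | starting material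
2 | (E)-4-methoxycinnamoyl chloride | COc1ccc(/C=C/C(=O)Cl)cc1 | starting material
3 | N,N'-bis[(E)-4-methoxycinnamoyl]butane-1,4-diamine | COc1ccc(/C=C/C(=O)NCCCCNC(=O)/C=C/c2ccc(OC)cc2)cc1 | intermediate
4 | paraformaldehyde (written as formaldehyde) | C=O | starting material
5 | 1,3-bis[(E)-4-methoxycinnamoyl]-1,3-diazepane (seven-membered cyclic N,N'-diacyl aminal) | COc1ccc(/C=C/C(=O)N2CCCCN(C2)C(=O)/C=C/c3ccc(OC)cc3)cc1 | intermediate
6 | N-vinylformamide | C=CNC=O | starting material
7 | (E)-N-formyl-3-(4-methoxyphenyl)-N-vinylacrylamide | COc1ccc(/C=C/C(=O)N(C=C)C=O)cc1 | intermediate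
8 | (E)-3-(4-methoxyphenyl)-N-vinylacrylamide | COc1ccc(/C=C/C(=O)NC=C)cc1 | intermediate
9 | ring-opened N-[(E)-4-methoxycinnamoyl]-N-alkylmethyleneiminium triflate, with the distal amide as O-trimethylsilyl imidate | COc1ccc(/C=C/C(=O)[N+](=C)CCCCN=C(O[Si](C)(C)C)/C=C/c2ccc(OC)cc2)cc1.[O-]S(=O)(=O)C(F)(F)F | intermediate
10 | 2-[(E)-4-methoxystyryl]-6-[(E)-4-methoxycinnamoylamino]-3-(4-silylimidatobutyl)-5,6-dihydro-4H-1,3-oxazin-3-ium triflate (racemic at C6) | COc1ccc(/C=C/C2=[N+](CCCCN=C(O[Si](C)(C)C)/C=C/c3ccc(OC)cc3)CCC(NC(=O)/C=C/c3ccc(OC)cc3)O2)cc1.[O-]S(=O)(=O)C(F)(F)F | intermediate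
11 | N10 O-trimethylsilyl imidate of 12 | COc1ccc(/C=C/C(=O)N(CCCNC(=O)/C=C/c2ccc(OC)cc2)CCCCN=C(O[Si](C)(C)C)/C=C/c2ccc(OC)cc2)cc1 | intermediate
12 | N1,N5,N10-tris[(E)-4-methoxycinnamoyl]spermidine | COc1ccc(/C=C/C(=O)NCCCCN(CCCNC(=O)/C=C/c2ccc(OC)cc2)C(=O)/C=C/c2ccc(OC)cc2)cc1 | intermediate
13 | N1,N5,N10-(E)-tri-p-coumaroylspermidine | O=C(/C=C/c1ccc(O)cc1)NCCCCN(CCCNC(=O)/C=C/c1ccc(O)cc1)C(=O)/C=C/c1ccc(O)cc1 | target

Total step count: 5. Longest linear sequence: 4 (steps 1, 2, 4, 5).

Steps most likely to fail

Step 4. The diacyl aminal may ionise too slowly. Acid-induced self-condensation and oligomerisation of the enamide would then outrun the union, or the second iminium stage could pick up a further enamide. The fallback sets out from 1, 2 and 4 and comes back to the route at 12. It gives up the ring and replaces the amide leaving group by chloride.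
- Excess 1 is monoacylated with 2 (CH2Cl2, 0 °C) to (E)-N-(4-aminobutyl)-3-(4-methoxyphenyl)acrylamide F1.
- F1 condenses with aqueous formaldehyde 4 to 1,3,5-tris{4-[(E)-4-methoxycinnamoylamino]butyl}-1,3,5-triazinane F2.
- After azeotropic drying, 2 (one equivalent per ring nitrogen, CH2Cl2, 0 °C → rt) cleaves and acylates the triazinane to the N-chloromethyl amide F3. This is the known acylative cleavage of hexahydrotriazines.
- F3 should ionise with catalytic ZnCl2 at −20 °C and take up 8 to give the oxazinium chloride F4.
- Et3SiH/TFA in the same flask should then give 12.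

Step 2. Intermolecular methylene bridging to oligomers may compete with seven-membered ring closure, and the acid may hydroxymethylate the anisyl rings. The fallback sets out from 3 and comes back at 5. It replaces the reversible acid-catalysed condensation by an irreversible double N-alkylation under basic conditions. The dianion of 3 (NaH, DMF, 0 °C, high dilution) is treated with dibromomethane by syringe pump. The first substitution gives the N-bromomethyl amide F5, which the second amide anion should capture at once to close the ring.

Step 5. The threefold cleavage may stall at partly methylated stages when boron complexes of the triamide precipitate. The polar triphenol may be lost on aqueous work-up, and the acid set free may erode the E geometry. The fallback sets out from 12 and comes back at 13. It inverts the polarity of the cleavage: the ether oxygen is no longer activated with a Lewis acid. Instead a soft nucleophile attacks the methyl carbon under basic, boron-free conditions (NaSEt in excess, DMF, 110 °C, argon, dark; then 1 M HCl). Thiolate addition to the cinnamamides is reversible at this temperature, and the phenoxides formed deactivate the acceptors.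

Further compounds
F1 | step 4 | (E)-N-(4-aminobutyl)-3-(4-methoxyphenyl)acrylamide | COc1ccc(/C=C/C(=O)NCCCCN)cc1
F2 | step 4 | 1,3,5-tris{4-[(E)-4-methoxycinnamoylamino]butyl}-1,3,5-triazinane | COc1ccc(/C=C/C(=O)NCCCCN2CN(CCCCNC(=O)/C=C/c3ccc(OC)cc3)CN(CCCCNC(=O)/C=C/c3ccc(OC)cc3)C2)cc1
F3 | step 4 | (E)-N-(chloromethyl)-3-(4-methoxyphenyl)-N-{4-[(E)-4-methoxycinnamoylamino]butyl}acrylamide | COc1ccc(/C=C/C(=O)NCCCCN(CCl)C(=O)/C=C/c2ccc(OC)cc2)cc1
F4 | step 4 | 2-[(E)-4-methoxystyryl]-6-[(E)-4-methoxycinnamoylamino]-3-{4-[(E)-4-methoxycinnamoylamino]butyl}-5,6-dihydro-4H-1,3-oxazin-3-ium chloride | COc1ccc(/C=C/C2=[N+](CCCCNC(=O)/C=C/c3ccc(OC)cc3)CCC(NC(=O)/C=C/c3ccc(OC)cc3)O2)cc1.[Cl-]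
F5 | step 2 | (E)-N-(bromomethyl)-3-(4-methoxyphenyl)-N-{4-[(E)-4-methoxycinnamoylamino]butyl}acrylamide | COc1ccc(/C=C/C(=O)NCCCCN(CBr)C(=O)/C=C/c2ccc(OC)cc2)cc1
F0 | step 5 | none | none
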